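**Strategy**

Each of the three flavan units is traced back to one (S)-flav-3-ene, and that to a flat flavone. The flavone is made in one operation from a 2-fluorobenzoate and an acetophenone: Claisen C-acylation forms C3–C4, and the diketonate oxygen then displaces fluoride from C8a of ring A, closing ring C through O1–C8a. The step exploits the fact that C4, once a carbonyl, sits ortho to the oxygen-bearing C8a of the pyrogallol-type ring A and activates it for substitution. Asymmetric hydrogenation later dearomatises the pyranone; face-complementary oxygenations of the flavene give the 2,3-trans and 2,3-cis units, which are joined C4 to C6 through thioether electrophiles.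

Key step: step 3

**Remarks on the chemistry**

- Flavan numbering is used throughout (O1, C2, C3, C4, C4a, C5–C8, C8a); ring A is the benzo ring, ring C the pyran ring, ring B the 2-aryl group. The α-face is the face of the 2-aryl group. Oritin and epioritin are the 2,3-trans and 2,3-cis 7,8,4'-trihydroxyflavan-3-ols.
- The target is read as epioritin-(4β→6)-oritin-(4α→6)-epioritin-4α-ol: upper unit (2R,3R,4S), middle unit (2R,3S,4R), lower unit (2R,3R,4R).
- The sense of induction in step 4 is assumed for the (R,R)-imidazolinium salt; if it proves opposite, the (S,S)-salt is used.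
- SINpEt·HBF4 is 1,3-bis[1-(naphthalen-1-yl)ethyl]-4,5-dihydroimidazolium tetrafluoroborate.
- 3-Fluorocatechol, benzyl bromide and 4'-(benzyloxy)acetophenone are taken as commercial.

**Route**

Step 1
Reactants: 1 3-fluorocatechol
Product: 2 1,2-bis(benzyloxy)-3-fluorobenzene
Conditions: BnBr (2.2 equiv), K2CO3, DMF, 60 °C
Reagents that add atoms: benzyl bromide BrCc1ccccc1
Why: Williamson ether synthesis protects both phenols as benzyl ethers, which tolerate every later base, hydride and Lewis acid and are removed together at the end; no stereocenter is involved.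

Step 2
Reactants: 2 1,2-bis(benzyloxy)-3-fluorobenzene
Product: 4 methyl 3,4-bis(benzyloxy)-2-fluorobenzoate, via aryllithium 3 (not isolated)
Conditions: n-BuLi, THF, −78 °C; cannulated into ClCO2Me (3 equiv), THF, −78 °C
Reagents that add atoms: methyl chloroformate COC(=O)Cl
Why: Fluorine-directed ortho-lithiation should take the most acidic C–H, ortho to fluorine, and holding −78 °C prevents loss of LiF to an aryne, while inverse addition to the chloroformate (acyl substitution) avoids double addition.

Step 3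
Reactants: 4 methyl 3,4-bis(benzyloxy)-2-fluorobenzoate, 5 1-[4-(benzyloxy)phenyl]ethan-1-one
Product: 7 7,8-bis(benzyloxy)-2-[4-(benzyloxy)phenyl]-4H-chromen-4-one, via diketone 6 (not isolated)
Conditions: KN(SiMe3)2 (2.2 equiv), THF, −78 °C to rt; then AcOH (1.0 equiv), DMF, 120 °C
Reagents that add atoms: none
Why: The potassium enolate of 5 attacks the ester carbonyl of 4 (Claisen condensation), which forms C3–C4, and the second equivalent of base stores the product as the enolate of diketone 6, so that C-acylation is driven to completion. On heating, the enolate oxygen on the ring B side, the future O1, adds to the fluorine-bearing C8a, whose Meisenheimer adduct is stabilised by the ortho C4 carbonyl just created and inductively by O8, and fluoride leaves to give the pyranone (intramolecular SNAr). The closest known reaction type is the tandem acylation/SNAr synthesis of chromones and 4-quinolones from 2-halobenzoyl electrophiles and ketone enolates. Ring C closes by addition–elimination at sp2 C8a, formally a 6-endo-trig attack in which the C4a=C8a bond relays the charge to the C4 carbonyl. No stereocenter is formed; the step needs C- rather than O-acylation (secured by the reversibility of ester acylation and the stable diketonate), O- rather than C-arylation (only oxygen reaches C8a through a six-membered transition state) and no premature loss of fluoride (intermolecular attack on 4 is slow at the acylation temperature, and methoxide is neutralised before heating).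

Step 4
Reactants: 7 7,8-bis(benzyloxy)-2-[4-(benzyloxy)phenyl]-4H-chromen-4-one
Product: 8 (2S,4S)-7,8-bis(benzyloxy)-2-[4-(benzyloxy)phenyl]chroman-4-ol
Conditions: H2 (100 bar), Ru(cod)(2-methylallyl)2 (5 mol %), (R,R)-SINpEt·HBF4 (10 mol %), KOtBu (15 mol %), toluene, 40 °C
Reagents that add atoms: none
Why: Ruthenium–NHC-catalysed asymmetric hydrogenation of the flavone should add H2 to C2=C3 under control of the chiral carbene ligand (sets C2) and then reduce the ketone from the same face (sets C4, 2,4-cis), while benzyl ethers and benzenoid rings are not expected to react with this homogeneous catalyst.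

Step 5
Reactants: 8 (2S,4S)-7,8-bis(benzyloxy)-2-[4-(benzyloxy)phenyl]chroman-4-ol
Product: 9 (2S)-7,8-bis(benzyloxy)-2-[4-(benzyloxy)phenyl]-2H-chromene
Conditions: Burgess reagent (methyl N-(triethylammoniosulfonyl)carbamate), THF, 50 °C
Reagents that add atoms: none
Why: Burgess dehydration should eliminate the benzylic sulfamate by a syn pathway toward the only β-hydrogens, at C3, under neutral conditions, so C2 is untouched and acid-induced cationic dimerisation of the electron-rich flavene is avoided.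

Step 6
Reactants: 9 (2S)-7,8-bis(benzyloxy)-2-[4-(benzyloxy)phenyl]-2H-chromene
Product: 12 (2R,3R,4R)-4-(benzylsulfanyl)-7,8-bis(benzyloxy)-2-[4-(benzyloxy)phenyl]chroman-3-yl acetate, via epoxide 10 (not isolated), via hydroxy sulfide 11 (not isolated)
Conditions: DMDO (1.05 equiv), acetone/CH2Cl2, −40 °C, volatiles removed cold; BnSH, Et3N (cat.), CH2Cl2, 0 °C; then Ac2O, DMAP (cat.), pyridine, rt
Reagents that add atoms: dimethyldioxirane CC1(C)OO1; benzyl mercaptan SCc1ccccc1; acetic anhydride CC(=O)OC(C)=O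
Why: Epoxidation of the styrene-type C3=C4 bond should occur anti to the 2-aryl group (sets C3, 2,3-trans), thiolate then opens the benzylic C4–O bond in SN2 fashion with inversion (sets C4, 3,4-trans), and acetylation installs the participating 3-acetoxy group.

Step 7
Reactants: 9 (2S)-7,8-bis(benzyloxy)-2-[4-(benzyloxy)phenyl]-2H-chromene
Product: 15 (2R,3S,4R)-7,8-bis(benzyloxy)-2-[4-(benzyloxy)phenyl]chromane-3,4-diyl diacetate, via iodo acetate 13 (not isolated), via hydroxy acetate 14 (not isolated)
Conditions: I2 (1.0 equiv), AgOAc (2.1 equiv), AcOH, rt; then H2O (1.1 equiv), 60 °C; then Ac2O, DMAP (cat.), pyridine, rt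
Reagents that add atoms: silver acetate CC(=O)[O-].[Ag+]; water O; acetic anhydride CC(=O)OC(C)=O
Why: Woodward cis-hydroxylation: iodonium formation anti to the 2-aryl group and anti opening by acetate at benzylic C4, then displacement of iodide at C3 by the neighbouring acetoxy group with inversion, should give a cis-fused dioxolanylium ion on the aryl face that water opens to the cis hydroxy acetate, so both oxygens end up syn to the 2-aryl group (all-cis, the face that epoxidation and osmylation do not reach), and acetylation gives the diacetate.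

Step 8
Reactants: 15 (2R,3S,4R)-7,8-bis(benzyloxy)-2-[4-(benzyloxy)phenyl]chromane-3,4-diyl diacetate
Product: 16 (2R,3S,4S)-4-(benzylsulfanyl)-7,8-bis(benzyloxy)-2-[4-(benzyloxy)phenyl]chroman-3-yl acetate
Conditions: BnSH (3 equiv), TMSOTf (0.2 equiv), CH2Cl2, −40 °C
Reagents that add atoms: benzyl mercaptan SCc1ccccc1
Why: SN1 thiolysis: ionisation of the benzylic 4-acetate (cation stabilised by O1 and O7), capture by the 3-acetoxy group on the α-face and attack of the thiol trans to O3 should give the 4β-thioether, the C4 centre being reset under control of C3.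

Step 9
Reactants: 12 (2R,3R,4R)-4-(benzylsulfanyl)-7,8-bis(benzyloxy)-2-[4-(benzyloxy)phenyl]chroman-3-yl acetate, 15 (2R,3S,4R)-7,8-bis(benzyloxy)-2-[4-(benzyloxy)phenyl]chromane-3,4-diyl diacetate
Product: 17 protected oritin-(4α→6)-epioritin-4α-ol dimer (middle unit 3-acetate, lower unit 3,4-diacetate, six benzyl ethers)
Conditions: AgBF4 (2 equiv), 2,6-di-tert-butyl-4-methylpyridine (2 equiv), 15 (3 equiv), THF, 0 °C, slow addition of 12
Reagents that add atoms: none
Why: Thiophilic activation and Friedel–Crafts alkylation: the silver cation removes benzylthiolate with anchimeric help of the trans 3-acetoxy group, and the β-face dioxolanylium ion is opened at C4 from the α-face by C6 of 15 (para to O1 and ortho to O7, the most nucleophilic ring carbon), which sets the 3,4-trans (4α→6) bond; the benzylic acetate of 15 is not ionised by silver, and excess 15 with slow addition of 12 should suppress self-condensation.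

Step 10
Reactants: 16 (2R,3S,4S)-4-(benzylsulfanyl)-7,8-bis(benzyloxy)-2-[4-(benzyloxy)phenyl]chroman-3-yl acetate, 17 protected oritin-(4α→6)-epioritin-4α-ol dimer
Product: 18 protected epioritin-(4β→6)-oritin-(4α→6)-epioritin-4α-ol trimer (four acetates, nine benzyl ethers)
Conditions: AgBF4 (2 equiv), 2,6-di-tert-butyl-4-methylpyridine (2 equiv), 17 (1.5 equiv), THF, 0 °C, slow addition of 16
Reagents that add atoms: none
Why: The same silver-mediated Friedel–Crafts alkylation: the α-face dioxolanylium ion from 16 should be opened from the β-face by the only remaining C6–H of an oxygen-flanked ring A in 17, that of the middle unit, which sets the 3,4-trans (4β→6) bond of the upper unit.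

Step 11
Reactants: 18 protected trimer (four acetates, nine benzyl ethers)
Product: 19 nona-O-benzyl trimer with free 3-OH groups and free lower 4-OH
Conditions: NaOMe (cat.), MeOH/THF, rt
Reagents that add atoms: none
Why: Zemplén transesterification removes the four acetates while all phenols are still benzylated, so no oxidisable phenoxide is exposed and no stereocenter is touched.

Step 12
Reactants: 19 nona-O-benzyl trimer
Product: 20 epioritin-(4β→6)-oritin-(4α→6)-epioritin-4α-ol (target)
Conditions: H2 (1 atm), Pd(OH)2/C, THF/MeOH, rt, stopped at complete debenzylation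
Reagents that add atoms: none
Why: Hydrogenolysis of the nine aryl benzyl ethers under neutral conditions should leave the benzylic C4–OH, the C2–O1 bonds and the diarylmethine interflavan bonds intact, since these cleave much more slowly without acid.

**Compound list**

1 | 3-fluorobenzene-1,2-diol (3-fluorocatechol) | Oc1cccc(F)c1O | starting material
2 | 1,2-bis(benzyloxy)-3-fluorobenzene | Fc1cccc(OCc2ccccc2)c1OCc1ccccc1 | intermediate
3 | [3,4-bis(benzyloxy)-2-fluorophenyl]lithium | [Li]c1ccc(OCc2ccccc2)c(OCc2ccccc2)c1F | intermediate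
4 | methyl 3,4-bis(benzyloxy)-2-fluorobenzoate | COC(=O)c1ccc(OCc2ccccc2)c(OCc2ccccc2)c1F | intermediate
5 | 1-[4-(benzyloxy)phenyl]ethan-1-one | CC(=O)c1ccc(OCc2ccccc2)cc1 | starting material
6 | 1-[3,4-bis(benzyloxy)-2-fluorophenyl]-3-[4-(benzyloxy)phenyl]propane-1,3-dione (present as its potassium enolate) | O=C(CC(=O)c1ccc(OCc2ccccc2)cc1)c1ccc(OCc2ccccc2)c(OCc2ccccc2)c1F | intermediate
7 | 7,8-bis(benzyloxy)-2-[4-(benzyloxy)phenyl]-4H-chromen-4-one | O=c1cc(-c2ccc(OCc3ccccc3)cc2)oc2c(OCc3ccccc3)c(OCc3ccccc3)ccc12 | intermediate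
8 | (2S,4S)-7,8-bis(benzyloxy)-2-[4-(benzyloxy)phenyl]chroman-4-ol (2,4-cis) | c1cc2c(c(OCc3ccccc3)c1OCc1ccccc1)O[C@H](c1ccc(OCc3ccccc3)cc1)C[C@@H]2O | intermediate
9 | (2S)-7,8-bis(benzyloxy)-2-[4-(benzyloxy)phenyl]-2H-chromene | c1cc2c(c(OCc3ccccc3)c1OCc1ccccc1)O[C@H](c1ccc(OCc3ccccc3)cc1)C=C2 | intermediate
10 | 3β,4β-epoxide of 9 (oxirane oxygen anti to the 2-aryl group) | c1cc2c(c(OCc3ccccc3)c1OCc1ccccc1)O[C@H](c1ccc(OCc3ccccc3)cc1)[C@H]3O[C@@H]23 | intermediate
11 | (2R,3R,4R)-4-(benzylsulfanyl)-7,8-bis(benzyloxy)-2-[4-(benzyloxy)phenyl]chroman-3-ol (2,3-trans-3,4-trans) | c1cc2c(c(OCc3ccccc3)c1OCc1ccccc1)O[C@H](c1ccc(OCc3ccccc3)cc1)[C@@H](O)[C@@H]2SCc1ccccc1 | intermediate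
12 | (2R,3R,4R)-4-(benzylsulfanyl)-7,8-bis(benzyloxy)-2-[4-(benzyloxy)phenyl]chroman-3-yl acetate (2,3-trans-3,4-trans) | c1cc2c(c(OCc3ccccc3)c1OCc1ccccc1)O[C@H](c1ccc(OCc3ccccc3)cc1)[C@@H](OC(C)=O)[C@@H]2SCc1ccccc1 | intermediate
13 | (2R,3R,4R)-7,8-bis(benzyloxy)-2-[4-(benzyloxy)phenyl]-3-iodochroman-4-yl acetate (3β-iodo, 4α-acetoxy) | c1cc2c(c(OCc3ccccc3)c1OCc1ccccc1)O[C@H](c1ccc(OCc3ccccc3)cc1)[C@@H](I)[C@@H]2OC(C)=O | intermediate
14 | (2R,3R,4R)-7,8-bis(benzyloxy)-2-[4-(benzyloxy)phenyl]-4-hydroxychroman-3-yl acetate (all-cis; drawn as the 3-acetate, the 4-acetate regioisomer converges on 15) | c1cc2c(c(OCc3ccccc3)c1OCc1ccccc1)O[C@H](c1ccc(OCc3ccccc3)cc1)[C@H](OC(C)=O)[C@@H]2O | intermediate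
15 | (2R,3S,4R)-7,8-bis(benzyloxy)-2-[4-(benzyloxy)phenyl]chromane-3,4-diyl diacetate (2,3-cis-3,4-cis) | c1cc2c(c(OCc3ccccc3)c1OCc1ccccc1)O[C@H](c1ccc(OCc3ccccc3)cc1)[C@H](OC(C)=O)[C@@H]2OC(C)=O | intermediate
16 | (2R,3S,4S)-4-(benzylsulfanyl)-7,8-bis(benzyloxy)-2-[4-(benzyloxy)phenyl]chroman-3-yl acetate (2,3-cis-3,4-trans) | c1cc2c(c(OCc3ccccc3)c1OCc1ccccc1)O[C@H](c1ccc(OCc3ccccc3)cc1)[C@H](OC(C)=O)[C@H]2SCc1ccccc1 | intermediate
17 | protected oritin-(4α→6)-epioritin-4α-ol dimer: C4 of the unit from 12 bonded to C6 of unit 15, 3,4-trans | c1cc2c(c(OCc3ccccc3)c1OCc1ccccc1)O[C@H](c1ccc(OCc3ccccc3)cc1)[C@@H](OC(C)=O)[C@@H]2c1cc2c(c(OCc3ccccc3)c1OCc1ccccc1)O[C@H](c1ccc(OCc3ccccc3)cc1)[C@H](OC(C)=O)[C@@H]2OC(C)=O | intermediate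
18 | protected trimer: tetra-O-acetyl nona-O-benzyl epioritin-(4β→6)-oritin-(4α→6)-epioritin-4α-ol | O(Cc5ccccc5)c1ccc([C@H]2Oc3c(ccc(OCc5ccccc5)c3OCc5ccccc5)[C@H](c3cc4c(c(OCc5ccccc5)c3OCc5ccccc5)O[C@H](c3ccc(OCc5ccccc5)cc3)[C@@H](OC(C)=O)[C@@H]4c3cc4c(c(OCc5ccccc5)c3OCc5ccccc5)O[C@H](c3ccc(OCc5ccccc5)cc3)[C@H](OC(C)=O)[C@@H]4OC(C)=O)[C@H]2OC(C)=O)cc1 | intermediate
19 | nona-O-benzyl epioritin-(4β→6)-oritin-(4α→6)-epioritin-4α-ol | O(Cc5ccccc5)c1ccc([C@H]2Oc3c(ccc(OCc5ccccc5)c3OCc5ccccc5)[C@H](c3cc4c(c(OCc5ccccc5)c3OCc5ccccc5)O[C@H](c3ccc(OCc5ccccc5)cc3)[C@@H](O)[C@@H]4c3cc4c(c(OCc5ccccc5)c3OCc5ccccc5)O[C@H](c3ccc(OCc5ccccc5)cc3)[C@H](O)[C@@H]4O)[C@H]2O)cc1 | intermediate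
20 | epioritin-(4β→6)-oritin-(4α→6)-epioritin-4α-ol | Oc1ccc([C@H]2Oc3c(ccc(O)c3O)[C@H](c3cc4c(c(O)c3O)O[C@H](c3ccc(O)cc3)[C@@H](O)[C@@H]4c3cc4c(c(O)c3O)O[C@H](c3ccc(O)cc3)[C@H](O)[C@@H]4O)[C@H]2O)cc1 | target

**Step count and risks**

Total steps: 12. Longest linear sequence: 10 steps (1 → 2 → 4 → 7 → 8 → 9 → 15 → 17 → 18 → 19 → 20; the branch through 16 is equally long).

Most likely to fail:

1. Step 7. Ring A may be iodinated at C6 in competition with the alkene, and the iodo acetate may ionise at C4, which would erode the anti relationship needed for acetoxy participation and so the all-cis outcome.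

2. Step 10. The electrophile 16 may self-condense through its own C6, and the hindered dimer 17, which cannot be used in large excess, may attack too slowly. The fallback sets out from 9 and 16 and returns at 18; it builds the trimer from the top so that the nucleophile is always a monomer in excess. Dihydroxylation of 9 with OsO4 (cat.) and N-methylmorpholine N-oxide, anti to the aryl group, should give the 2,3-trans-3,4-cis diol F1, and acetylation gives the diacetate F2, whose benzylic acetate silver does not ionise. Coupling of 16 with excess F2 under AgBF4 should give the upper–middle dimer F3. BnSH with catalytic TMSOTf then exchanges the middle-unit 4-acetate for the 4α-thioether through 3-acetoxy participation, giving the thioether dimer F4. Coupling of F4 with excess 15 under AgBF4 gives 18.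

3. Step 12. Over-reduction may occur, that is hydrogenolysis of the benzylic C4–OH of the lower unit during the long debenzylation. The fallback sets out from 19 and returns at 20; it masks that carbon as a ketone. MnO2 in CH2Cl2 should oxidise only the benzylic 4-hydroxyl and give the nona-O-benzyl ketone F5. Hydrogenolysis over Pd(OH)2/C gives the free phenolic ketone F6. NaBH4 in MeOH at −20 °C should attack anti to the axial 3-hydroxyl and give the 3,4-cis alcohol, 20.

**Further compounds**

F1 | step 10 | (2R,3S,4S)-7,8-bis(benzyloxy)-2-[4-(benzyloxy)phenyl]chromane-3,4-diol (2,3-trans-3,4-cis) | c1cc2c(c(OCc3ccccc3)c1OCc1ccccc1)O[C@H](c1ccc(OCc3ccccc3)cc1)[C@@H](O)[C@H]2O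
F2 | step 10 | (2R,3R,4S)-7,8-bis(benzyloxy)-2-[4-(benzyloxy)phenyl]chromane-3,4-diyl diacetate (2,3-trans-3,4-cis) | c1cc2c(c(OCc3ccccc3)c1OCc1ccccc1)O[C@H](c1ccc(OCc3ccccc3)cc1)[C@@H](OC(C)=O)[C@H]2OC(C)=O
F3 | step 10 | protected epioritin-(4β→6)-oritin dimer with the middle unit as 3,4-cis 3,4-diacetate | O(Cc5ccccc5)c1ccc([C@H]2Oc3c(ccc(OCc5ccccc5)c3OCc5ccccc5)[C@H](c3cc4c(c(OCc5ccccc5)c3OCc5ccccc5)O[C@H](c3ccc(OCc5ccccc5)cc3)[C@@H](OC(C)=O)[C@H]4OC(C)=O)[C@H]2OC(C)=O)cc1
F4 | step 10 | protected epioritin-(4β→6)-oritin dimer with the middle unit as 3-acetate 4α-benzyl thioether | O(Cc5ccccc5)c1ccc([C@H]2Oc3c(ccc(OCc5ccccc5)c3OCc5ccccc5)[C@H](c3cc4c(c(OCc5ccccc5)c3OCc5ccccc5)O[C@H](c3ccc(OCc5ccccc5)cc3)[C@@H](OC(C)=O)[C@@H]4SCc5ccccc5)[C@H]2OC(C)=O)cc1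
F5 | step 12 | nona-O-benzyl trimer with the lower unit as 2,3-cis-3-hydroxyflavan-4-one | O(Cc5ccccc5)c1ccc([C@H]2Oc3c(ccc(OCc5ccccc5)c3OCc5ccccc5)[C@H](c3cc4c(c(OCc5ccccc5)c3OCc5ccccc5)O[C@H](c3ccc(OCc5ccccc5)cc3)[C@@H](O)[C@@H]4c3cc4c(c(OCc5ccccc5)c3OCc5ccccc5)O[C@H](c3ccc(OCc5ccccc5)cc3)[C@H](O)C4=O)[C@H]2O)cc1
F6 | step 12 | free phenolic trimer with the lower unit as 2,3-cis-3-hydroxyflavan-4-one | Oc1ccc([C@H]2Oc3c(ccc(O)c3O)[C@H](c3cc4c(c(O)c3O)O[C@H](c3ccc(O)cc3)[C@@H](O)[C@@H]4c3cc4c(c(O)c3O)O[C@H](c3ccc(O)cc3)[C@H](O)C4=O)[C@H]2O)cc1
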